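**An easy start.** The easiest thing to read from the runs is where they stop. Friday's Q reads 0% at 12.0 min and Tuesday's reads 0% at 40.0 min, and L stays flat afterwards, so both runs end with Q used up.

| flask | Q | Z | remark | time |
|---|---|---|---|---|
| Friday's | 1 M | 2 M | run made earlier |  |
| Tuesday's | 2 M | 3 M | run made earlier |  |
| flask | 2.0 M | 2.00 M |  | 80 min |

| run | time / min | Q / % | L / % |
|---|---|---|---|
| Friday's | 5.00 | 14 | 47 |
| Friday's | 12.0 | 0 | 59 |
| Friday's | 30.0 | 0 | 57 |
| Friday's | 60.0 | 0 | 59 |
| Tuesday's | 8.00 | 1 | 35 |
| Tuesday's | 25.0 | 1 | 38 |
| Tuesday's | 40.0 | 0 | 38 |
| Tuesday's | 60.0 | 0 | 38 |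

(readings scatter by 1.5 percentage points)

- solid, in amounts per volume of the solution: Z
- at the start none of Z is in solution
- the reaction counts as stopped when no species that holds the Q changes by six tenths of a point or more over the second half of the time

- the state of affairs at 80 min: stopped, and by what, or still going (for what has run out or reacted, a solid counts together with what of it has only dissolved) (forward and back rates have come level / G has run out first / it is still moving / all of Q has reacted)
- conversion of Q at 80 min
- amount of L at 80 min, in percent of the Q charged

**Two routes.** L levels off at 58.3% on Friday and 38.0% on Tuesday, with twice the Q. We suppose that Q is lost at a rate constant times c_Q squared, and goes to L at a rate constant times c_Q and dissolved Z. At equal dissolved Z, L formed over Q lost then falls as c_Q rises.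

**Split concentration.** The charged c_Q times L formed over Q lost gives 1.40 M on Friday and 1.23 M on Tuesday, as readings lower despite Tuesday's extra Z. This is a selectivity factor in concentration form. Their mean, S, the split concentration, is 1.31 M, and with dissolved Z taken as equal, the share of L over a whole run is S over S plus the charged c_Q. The rule is rough, since the two values differ.

**Our reckoning.** For this flask we expect Q to be used up and L at 39.6%. At one Z per L, that takes 0.793 M of the 2.00 M of Z charged.

**The forecast.** It says all of Q has reacted, with conversion 100% (98% to 100%) and L 37% (29% to 40%), noting that “extra solid did not help”. Our figure stands 2.6 percentage points above its figure.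

**The flask.** The result is all of Q has reacted, with conversion 100% and L 38.6%, which puts S here at 1.26 M.

    2 Q → X (k = 0.00260 M⁻¹ s⁻¹)
    Z ⇌ G, rate k2*(cs2 - [G]) while solid is left; crystals form when [G] > cs2 (solubility = 1.70 M, k = 0.00210 s⁻¹)
    Q + G ⇌ L + J (K = 14.0, k = 0.0190 M⁻¹ s⁻¹)
    J → D (k = 0.00300 s⁻¹)

**What to watch.** In this flask conversion is half done by 1.31 min, and at 5.33 min, which is later, the forward step to L, its way back not counted, uses Q 7.8 times as fast as the pairing into X. X nevertheless ends at 61.4% of the Q charged, against L at 38.6%; the first minutes are the ones to read.

**Second flask.** For a flask like this one but charged with 1.2 M of Q, S gives 52.2% of L. The computed second flask gives 52.8%.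

Readings and results were generated by integration on assumed constants, and the scatter is random.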